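**Plan**

- Hardest feature: C2 lies β to the C4 ketone with O1 as leaving group. Any chalcone-type closure or basic step reopens ring C (retro-oxa-Michael), which racemises C2 and, because O1 and O5 both flank the acyl carbon C4a, also exchanges 6- for 8-geranyl.
- Retrosynthesis: cut C2–C1′ (phenyl) first, then C6–C1″ (geranyl), then C6–I, then the pyranone (O1–C2 and C2–C3) back to a mirror-symmetric 2,6-dihydroxy-4-methoxyacetophenone.
- Forward: ring C is closed first, as a flat 4H-chromen-4-one, on the symmetric acetophenone, so there is no regiochemical choice. The 5-OH···O=C4 chelate then directs iodination to C6, and a Stille coupling brings in the intact (E)-geranyl chain.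
- Enabling feature: O1–C2=C3–C4=O of ring C is a vinylogous ester with C2 as its β-carbon. The phenyl ring and the only stereocentre can therefore be delivered together to the planar pyranone by catalytic asymmetric conjugate arylation (a dearomatising addition), and ring C is never opened.
- Stereochemistry: C2 (S) comes from the chiral Rh–bisphosphine catalyst in the last step, with nothing after it. The 2″E alkene is carried unchanged from geranyl chloride.

Key step: step 5

Assumption: the Rh/(S)-biaryl-bisphosphine catalyst is taken to deliver phenyl to the chromone face that gives 2S, in the sense in which (S)-biaryl bisphosphines give (S)-3-arylcyclohexanones. If a calibration run on the geranyl-free chromone (which gives pinostrobin) shows the opposite sense, the (R)-ligand is used.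

**Route**

Step 1
Reactants: 1 2',6'-dihydroxy-4'-methoxyacetophenone
Product: 3 5-hydroxy-7-methoxy-4H-chromen-4-one, via enaminone 2 (not isolated)
Conditions: Me2NCH(OMe)2 (2.5 equiv), toluene, 95 °C; evaporate; then conc. HCl, CH2Cl2, 40 °C
Reagents that add atoms: N,N-dimethylformamide dimethyl acetal, COC(OC)N(C)C
Why: Condensation of the methyl ketone with the formamide acetal to the enaminone, then acid-promoted addition–elimination of an ortho phenol with loss of dimethylamine, is the standard enaminone route to chromones; the two ortho hydroxyls of 1 are equivalent by symmetry, so only one chromone can form and the other hydroxyl becomes the chelated 5-OH.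

Step 2
Reactants: 3 5-hydroxy-7-methoxy-4H-chromen-4-one
Product: 4 5-hydroxy-6-iodo-7-methoxy-4H-chromen-4-one
Conditions: NIS (1.05 equiv), DMF, 0 °C to rt, dark
Reagents that add atoms: N-iodosuccinimide, O=C1CCC(=O)N1I
Why: Electrophilic aromatic iodination, in which the free, C4=O-chelated 5-OH of 5-hydroxy-7-alkoxy-chromones and -flavones should steer neutral NIS to its ortho carbon C6 and not to C8, while the pyranone C3 is far less nucleophilic than the phloroglucinol-type ring A.

Step 3
Reactants: 5 geranyl chloride
Product: 6 tributyl[(2E)-3,7-dimethylocta-2,6-dien-1-yl]stannane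
Conditions: Bu3SnH, LDA, THF, 0 °C; then 5, −78 °C to rt
Reagents that add atoms: tributyltin hydride, CCCC[SnH](CCCC)CCCC
Why: SN2 displacement of the primary allylic chloride by the stannyl anion at low temperature should give the linear allylstannane and leave the 2E double bond untouched.

Step 4
Reactants: 4 5-hydroxy-6-iodo-7-methoxy-4H-chromen-4-one; 6 tributyl[(2E)-3,7-dimethylocta-2,6-dien-1-yl]stannane
Product: 7 6-[(2E)-3,7-dimethylocta-2,6-dien-1-yl]-5-hydroxy-7-methoxy-4H-chromen-4-one
Conditions: Pd(PPh3)4 (5 mol %), 6 (1.3 equiv), DMF, 90 °C, degassed
Reagents that add atoms: none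
Why: Migita–Kosugi–Stille coupling, in which oxidative addition into the C6–I bond, allyl transfer from tin and reductive elimination at the unhindered primary allyl terminus should give the linear 2E-geranyl arene, as in the linear prenylation of iodoflavones with prenylstannanes, under neutral conditions that spare the base-sensitive pyranone and the free 5-OH.

Step 5
Reactants: 7 6-[(2E)-3,7-dimethylocta-2,6-dien-1-yl]-5-hydroxy-7-methoxy-4H-chromen-4-one; 8 phenylboronic acid
Product: 9 (2S)-6-geranylpinostrobin
Conditions: [RhCl(C2H4)2]2 (2.5 mol %), (S)-MeO-F12-BIPHEP [(S)-6,6'-dimethoxy-2,2'-bis{bis(3,4,5-trifluorophenyl)phosphino}biphenyl] (5.5 mol %), aq KOH (10 mol %), PhB(OH)2 (3 equiv), toluene/H2O 10:1, 60 °C; NH4Cl work-up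
Reagents that add atoms: none
Why: This is a Rh(I)-catalysed asymmetric 1,4-addition of an arylboronic acid to a chromone (Hayashi–Miyaura type, known to give flavanones): B-to-Rh transmetalation gives Ph–Rh(P*P), which coordinates C2=C3 of the flat pyranone, inserts syn to place phenyl on C2, and is released from the oxa-π-allyl rhodium enolate by protonolysis with water, regenerating Rh–OH. No ring is closed, since ring C is already in place, so the O1–C2 bond is neither made nor broken and neither racemisation nor 6/8-geranyl exchange by retro-oxa-Michael can occur. The C2 stereocentre is set by the axially chiral ligand alone, because the planar achiral substrate offers no bias; the (S)-ligand is expected to block the face that would lead to 2R, by the quadrant model established for Rh–biaryl-bisphosphine additions to cyclic enones. The step needs 1,4- over 1,2-addition and no second arylation: the 5-OH···O=C4 hydrogen bond should raise conjugate reactivity, and the chelated product ketone, flanked by the substituted ring A, should not be attacked in the absence of strong base. It also needs chemoselectivity against the geranyl chain, which the two unactivated trisubstituted alkenes secure because they do not insert into aryl–Rh(I). The chelating 5-hydroxy-4-keto unit may bind rhodium like an acetylacetonate, which is why the electron-poor ligand, excess boronic acid and 60 °C are chosen.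

**Compound list**

1 | 2',6'-dihydroxy-4'-methoxyacetophenone | CC(=O)c1c(O)cc(OC)cc1O | starting material
2 | (E)-3-(dimethylamino)-1-(2,6-dihydroxy-4-methoxyphenyl)prop-2-en-1-one | CN(C)/C=C/C(=O)c1c(O)cc(OC)cc1O | intermediate
3 | 5-hydroxy-7-methoxy-4H-chromen-4-one | COc1cc(O)c2c(c1)OC=CC2=O | intermediate
4 | 5-hydroxy-6-iodo-7-methoxy-4H-chromen-4-one | COc1cc2OC=CC(=O)c2c(O)c1I | intermediate
5 | geranyl chloride, (2E)-1-chloro-3,7-dimethylocta-2,6-diene | ClC/C=C(\C)CCC=C(C)C | starting material
6 | tributyl[(2E)-3,7-dimethylocta-2,6-dien-1-yl]stannane | CCCC[Sn](CCCC)(CCCC)C/C=C(\C)CCC=C(C)C | intermediate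
7 | 6-[(2E)-3,7-dimethylocta-2,6-dien-1-yl]-5-hydroxy-7-methoxy-4H-chromen-4-one | COc1cc2OC=CC(=O)c2c(O)c1C/C=C(\C)CCC=C(C)C | intermediate
8 | phenylboronic acid | OB(O)c1ccccc1 | starting material
9 | (2S)-6-geranylpinostrobin, (2S)-6-[(2E)-3,7-dimethylocta-2,6-dien-1-yl]-5-hydroxy-7-methoxy-2-phenyl-2,3-dihydro-4H-chromen-4-one | COc1cc2c(c(O)c1C/C=C(\C)CCC=C(C)C)C(=O)C[C@@H](c1ccccc1)O2 | target

**Step count**

Total: 5 steps. Longest linear sequence: 4 steps (1 → 3 → 4 → 7 → 9); step 3 is a one-step side branch.

**Steps most likely to fail**

1. Step 5. The 5-hydroxy-4-keto chelate may sequester rhodium so that turnover stalls, or discrimination between the two faces of C2 may be insufficient. The fallback sets out from 7 and replaces asymmetric addition by racemic addition and kinetic resolution. Conjugate phenylation of 7 with an achiral, more active catalyst ([Rh(OH)(cod)]2, PhB(OH)2, dioxane/H2O) should give racemic 6-geranylpinostrobin F1. F1 is then resolved by asymmetric transfer hydrogenation (Cp*RhCl(TsDPEN), HCO2H/Et3N, EtOAc), with the catalyst antipode chosen so that the (2R)-enantiomer is reduced to the cis-flavan-4-ol F2. The untouched (2S)-ketone is isolated, and the route is rejoined at 9.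

2. Step 4. Partial E-to-Z isomerisation of the 2″ alkene through the σ/π-allylpalladium intermediate, coupling at the tertiary allyl terminus, or protodeiodination may erode the product. The fallback sets out from 4 and reverses the polarity of the partners. Pd-catalysed stannylation of 4 with hexamethylditin (Pd(PPh3)4, dioxane, 100 °C) should give 5-hydroxy-7-methoxy-6-(trimethylstannyl)-4H-chromen-4-one F3. F3 is coupled with geranyl bromide (Pd2(dba)3, AsPh3, THF, 50 °C), where the η3-geranyl–palladium species arises by oxidative addition with retention of the E geometry and is arylated at its primary carbon. The route is rejoined at 7.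

3. Step 2. Competing iodination at C8 or di-iodination may give regioisomers that are hard to separate. The fallback sets out from 1 and introduces the geranyl group before ring closure. C-alkylation of 1 with geranyl bromide (aq KOH, 0 °C) should give 3'-geranyl-2',6'-dihydroxy-4'-methoxyacetophenone F4, the only C-monoalkyl product the symmetric ring allows. Under the conditions of step 1, F4 passes through its enaminone F5 and closes through either hydroxyl, giving 7 together with 8-geranyl-5-hydroxy-7-methoxy-4H-chromen-4-one F6. The two chromones are separated by chromatography, and the route is rejoined at 7, bypassing steps 2 to 4.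

Further compounds
F1 | step 5 | racemic 6-geranylpinostrobin | COc1cc2c(c(O)c1C/C=C(\C)CCC=C(C)C)C(=O)CC(c1ccccc1)O2
F2 | step 5 | (2R,4R)-6-[(2E)-3,7-dimethylocta-2,6-dien-1-yl]-7-methoxy-2-phenylchromane-4,5-diol | COc1cc2c(c(O)c1C/C=C(\C)CCC=C(C)C)[C@H](O)C[C@H](c1ccccc1)O2
F3 | step 4 | 5-hydroxy-7-methoxy-6-(trimethylstannyl)-4H-chromen-4-one | COc1cc2OC=CC(=O)c2c(O)c1[Sn](C)(C)C
F4 | step 2 | 3'-geranyl-2',6'-dihydroxy-4'-methoxyacetophenone | CC(=O)c1c(O)cc(OC)c(C/C=C(\C)CCC=C(C)C)c1O
F5 | step 2 | (E)-3-(dimethylamino)-1-{3-[(2E)-3,7-dimethylocta-2,6-dien-1-yl]-2,6-dihydroxy-4-methoxyphenyl}prop-2-en-1-one | CN(C)/C=C/C(=O)c1c(O)cc(OC)c(C/C=C(\C)CCC=C(C)C)c1O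
F6 | step 2 | 8-[(2E)-3,7-dimethylocta-2,6-dien-1-yl]-5-hydroxy-7-methoxy-4H-chromen-4-one | COc1cc(O)c2C(=O)C=COc2c1C/C=C(\C)CCC=C(C)C
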